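**Retrosynthetic overview**
1. Feature: in the 1,2-dioxane ring (O–O, C3, C4, C5, C6) the two C–O bonds at C3 and C6 are 1,4-related across C4–C5, so the ring is the dioxygen adduct of a (3E,5E)-4,6-dimethyl-3,5-dienoic acid. The lactone C4–O bond then comes from the C1 carboxyl adding across the C4=C5 bond that the cycloaddition leaves behind.
2. Ring order: 1,2-dioxine first by (4+2) addition of singlet oxygen (step 12), γ-lactone second by iodolactonisation (step 13), then reductive removal of iodine (step 14).
3. Diene acid: C4–C5 bond by Negishi coupling of the C5–C16 (E)-vinyl iodide with a C1–C4 alkenylzinc made by hydrozirconation of a pent-3-yn-1-ol ether, then oxidation of C1 to the acid.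
4. Vinyl iodide: C8 from (R)-citronellal, C5 by Ohira–Bestmann alkynylation, C11=C12 by Julia–Kocienski olefination with a sulfone from (E)-5-phenylpent-4-en-1-ol, C6 methyl by Zr-catalysed carboalumination–iodination.

Key step: step 12

Remark: polyketide numbering is used throughout (C1 lactone carbonyl, C3 CH–OO, C4 C(CH3)–O of the lactone, C6 C(CH3)–OO, C8 CH(CH3), C11=C12 and C15=C16 the chain alkenes, phenyl on C16); in this numbering the target is (3S,4S,6R,8R). The two facial diastereomers of the cycloadduct are assumed to be separable by preparative HPLC.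

Step 1
Reactants: 1 (R)-citronellal [(3R)-3,7-dimethyloct-6-enal]
Product: 2 (4R)-4,8-dimethylnon-7-en-1-yne
Conditions: dimethyl (1-diazo-2-oxopropyl)phosphonate, K2CO3, MeOH, 0 °C to rt
Reagents that add atoms: Ohira–Bestmann reagent, dimethyl (1-diazo-2-oxopropyl)phosphonate, CC(=O)C(=[N+]=[N-])P(=O)(OC)OC
Why: The Ohira–Bestmann variant of the Seyferth–Gilbert homologation should convert the aldehyde into the terminal alkyne (new carbon = C5) under mild carbonate conditions, and the C8 centre is β to the carbonyl and cannot epimerise.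

Step 2
Reactants: 2 (4R)-4,8-dimethylnon-7-en-1-yne
Product: 4 (4R)-4-methylhept-6-ynal, via secondary ozonide 3 (not isolated)
Conditions: O3, CH2Cl2, −78 °C (Sudan Red 7B end-point); then PPh3, −78 °C to rt
Reagents that add atoms: ozone, [O-][O+]=O
Why: In this chemoselective ozonolysis the electron-rich trisubstituted alkene should be consumed far faster than the terminal alkyne, the dye marking the end-point, and PPh3 reduces the ozonide to the C11 aldehyde.

Step 3
Reactants: 5 (4E)-5-phenylpent-4-en-1-ol
Product: 6 1-phenyl-5-{[(4E)-5-phenylpent-4-en-1-yl]sulfanyl}-1H-tetrazole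
Conditions: 1-phenyl-1H-tetrazole-5-thiol, PPh3, diisopropyl azodicarboxylate, THF, 0 °C to rt
Reagents that add atoms: 1-phenyl-1H-tetrazole-5-thiol, Sc1nnnn1-c1ccccc1
Why: A Mitsunobu thioetherification of the primary alcohol with the acidic heteroaryl thiol should be clean and leaves the styrene untouched.

Step 4
Reactants: 6 1-phenyl-5-{[(4E)-5-phenylpent-4-en-1-yl]sulfanyl}-1H-tetrazole
Product: 7 1-phenyl-5-{[(4E)-5-phenylpent-4-en-1-yl]sulfonyl}-1H-tetrazole
Conditions: 30% H2O2, (NH4)6Mo7O24·4H2O (cat.), EtOH, 0 °C to rt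
Reagents that add atoms: hydrogen peroxide, OO
Why: Molybdate-catalysed peroxide oxidation takes the sulfide to the sulfone much faster than it epoxidises a styrene, which is why it is preferred to a peracid here.

Step 5
Reactants: 7 1-phenyl-5-{[(4E)-5-phenylpent-4-en-1-yl]sulfonyl}-1H-tetrazole; 4 (4R)-4-methylhept-6-ynal
Product: 9 [(1E,5E,9R)-9-methyldodeca-1,5-dien-11-yn-1-yl]benzene, via potassium sulfonyl carbanion 8 (not isolated)
Conditions: KN(SiMe3)2, DME, −60 °C; then 4, −60 °C to rt
Reagents that add atoms: none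
Why: The Julia–Kocienski olefination (addition, Smiles rearrangement, loss of SO2 and tetrazolate) should form C11=C12 with the E preference typical of phenyltetrazolyl sulfones with a potassium counter-ion in DME, the pre-formed carbanion adding to the aldehyde faster than it deprotonates the alkyne.

Step 6
Reactants: 9 [(1E,5E,9R)-9-methyldodeca-1,5-dien-11-yn-1-yl]benzene
Product: 11 [(1E,5E,9R,11E)-12-iodo-9,11-dimethyldodeca-1,5,11-trien-1-yl]benzene, via alkenyldimethylalane 10 (not isolated)
Conditions: AlMe3, Cp2ZrCl2 (cat.), CH2Cl2, 0 °C to rt; then I2, THF, −30 to 0 °C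
Reagents that add atoms: trimethylaluminium, C[Al](C)C; iodine, II
Why: Negishi's Zr-catalysed methylalumination adds methyl (to C6) and aluminium (to C5) syn across the terminal alkyne only, and iodinolysis with retention should give the (E)-iodide while the internal alkenes stay inert.

Step 7
Reactants: 12 pent-3-yn-1-ol
Product: 13 tert-butyldimethyl(pent-3-yn-1-yloxy)silane
Conditions: TBSCl, imidazole, DMF, rt
Reagents that add atoms: tert-butyldimethylsilyl chloride, CC(C)(C)[Si](C)(C)Cl
Why: Standard silylation masks the hydroxyl so that it consumes no Cp2ZrHCl in the next step.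

Step 8
Reactants: 13 tert-butyldimethyl(pent-3-yn-1-yloxy)silane; 11 [(1E,5E,9R,11E)-12-iodo-9,11-dimethyldodeca-1,5,11-trien-1-yl]benzene
Product: 16 tert-butyldimethyl{[(3E,5E,8R,11E,15E)-4,6,8-trimethyl-16-phenylhexadeca-3,5,11,15-tetraen-1-yl]oxy}silane, via alkenylzirconocene chloride 14 (not isolated), via alkenylzinc chloride 15 (not isolated)
Conditions: 13, Cp2ZrHCl, THF, 50 °C; then ZnCl2, 11, Pd(PPh3)4 (cat.), THF, rt
Reagents that add atoms: none
Why: Syn hydrozirconation of the 2-alkyne places zirconium on the methyl-bearing carbon (C4) under thermodynamic control, and transmetalation to zinc followed by Pd-catalysed Negishi coupling with the (E)-iodide should form the C4–C5 bond with retention at both alkenes, a combination established for alkenylzirconocenes from 2-alkynes.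

Step 9
Reactants: 16 tert-butyldimethyl{[(3E,5E,8R,11E,15E)-4,6,8-trimethyl-16-phenylhexadeca-3,5,11,15-tetraen-1-yl]oxy}silane
Product: 17 (3E,5E,8R,11E,15E)-4,6,8-trimethyl-16-phenylhexadeca-3,5,11,15-tetraen-1-ol
Conditions: Bu4NF, THF, 0 °C to rt
Reagents that add atoms: none
Why: Fluoride-induced desilylation should free the primary alcohol without touching the diene.

Step 10
Reactants: 17 (3E,5E,8R,11E,15E)-4,6,8-trimethyl-16-phenylhexadeca-3,5,11,15-tetraen-1-ol
Product: 18 (3E,5E,8R,11E,15E)-4,6,8-trimethyl-16-phenylhexadeca-3,5,11,15-tetraenal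
Conditions: Dess–Martin periodinane, NaHCO3, CH2Cl2, 0 °C; crude aldehyde used at once
Reagents that add atoms: none
Why: The buffered Dess–Martin oxidation works at neutral pH and low temperature, which should keep the β,γ-unsaturated aldehyde from moving into conjugation.

Step 11
Reactants: 18 (3E,5E,8R,11E,15E)-4,6,8-trimethyl-16-phenylhexadeca-3,5,11,15-tetraenal
Product: 19 (3E,5E,8R,11E,15E)-4,6,8-trimethyl-16-phenylhexadeca-3,5,11,15-tetraenoic acid
Conditions: NaClO2, NaH2PO4, 2-methylbut-2-ene (excess), t-BuOH/H2O, 0 °C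
Reagents that add atoms: sodium chlorite, [Na+].[O-]Cl=O
Why: The Pinnick oxidation converts the aldehyde into the acid at about pH 4 without enolisation, the excess alkene scavenger removing hypochlorous acid before it can attack the diene or the styrene.

Step 12
Reactants: 19 (3E,5E,8R,11E,15E)-4,6,8-trimethyl-16-phenylhexadeca-3,5,11,15-tetraenoic acid
Product: 20 2-{(3S,6R)-4,6-dimethyl-6-[(2R,5E,9E)-2-methyl-10-phenyldeca-5,9-dien-1-yl]-3,6-dihydro-1,2-dioxin-3-yl}acetic acid
Conditions: O2, 5,10,15,20-tetraphenylporphyrin (cat.), white LED, CH2Cl2, −20 °C; then preparative HPLC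
Reagents that add atoms: dioxygen, O=O
Why: Triplet tetraphenylporphyrin transfers its energy to O2, and the singlet oxygen so formed adds across C3 and C6 of the s-cis conformer of the (3E,5E)-diene in a concerted suprafacial (4+2) cycloaddition, the known endoperoxide-forming addition of singlet oxygen to acyclic 1,3-dienes. The six-membered 3,6-dihydro-1,2-dioxine ring is closed in this one cycloaddition, the C3–O and C6–O bonds forming together and the C4=C5 alkene remaining in the ring. Because the addition is suprafacial and both alkenes are E, the outer groups C2 and C7 end up cis (C3 hydrogen cis to the C6 methyl), which is the relative configuration of the target at C3 and C6. The remote C8 centre does not differentiate the two faces of the diene, so 20 and its (3R,6S,8R) isomer are expected in similar amounts and the latter is removed by preparative HPLC. The step needs chemoselectivity for the diene and periselectivity over the Schenck ene reaction: the electron-rich trisubstituted diene should react much faster than the 1,2-disubstituted alkene and the styrene, the C4 and C6 methyl groups destabilise the s-trans conformer by 1,3-allylic strain so that a cisoid geometry is populated, and low temperature in an aprotic solvent limits the ene and dioxetane pathways.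

Step 13
Reactants: 20 2-{(3S,6R)-4,6-dimethyl-6-[(2R,5E,9E)-2-methyl-10-phenyldeca-5,9-dien-1-yl]-3,6-dihydro-1,2-dioxin-3-yl}acetic acid
Product: 21 (3R,4S,4aR,7aS)-4-iodo-3,4a-dimethyl-3-[(2R,5E,9E)-2-methyl-10-phenyldeca-5,9-dien-1-yl]-3,4,4a,7a-tetrahydrofuro[3,2-c][1,2]dioxin-6(7H)-one (cis-fused iodolactone; iodine on C5 trans to the lactone oxygen)
Conditions: I2, NaHCO3, MeCN, 0 °C, dark
Reagents that add atoms: iodine, II
Why: In this iodolactonisation the carboxylate tethered to C3 opens the iodonium ion of C4=C5 in a 5-exo Markovnikov attack at tertiary C4 from its own face, which fixes C4 through the obligatory cis ring fusion and places iodine anti on C5, while the bicarbonate medium spares the peroxide and iodine adds only reversibly to the chain alkenes.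

Step 14
Reactants: 21 cis-fused iodolactone (3S,4R,5S,6R,8R in polyketide numbering)
Product: 22 (3R,4aS,7aS)-3,4a-dimethyl-3-[(2R,5E,9E)-2-methyl-10-phenyldeca-5,9-dien-1-yl]-3,4,4a,7a-tetrahydrofuro[3,2-c][1,2]dioxin-6(7H)-one (CNP0365311.2)
Conditions: Bu3SnH (excess), Et3B (cat.), trace air, toluene, 0 °C to rt
Reagents that add atoms: none
Why: Radical chain deiodination (iodine abstraction by the stannyl radical, then fast hydrogen transfer to the C5 radical) turns C5 into a methylene without touching C3, C4, C6 or C8, and room-temperature initiation with high hydride concentration should outrun any attack on the ring O–O bond, whose endocyclic geometry disfavours radical displacement at oxygen.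

**Compound list**
1 | (R)-citronellal, (3R)-3,7-dimethyloct-6-enal | C[C@H](CCC=C(C)C)CC=O | starting material
2 | (4R)-4,8-dimethylnon-7-en-1-yne | C[C@H](CCC=C(C)C)CC#C | intermediate
3 | secondary ozonide of 2, 3,3-dimethyl-5-[(3R)-3-methylhex-5-yn-1-yl]-1,2,4-trioxolane (not isolated) | C[C@H](CCC1OOC(C)(C)O1)CC#C | intermediate
4 | (4R)-4-methylhept-6-ynal | C[C@H](CCC=O)CC#C | intermediate
5 | (4E)-5-phenylpent-4-en-1-ol | OCCC/C=C/c1ccccc1 | starting material
6 | 1-phenyl-5-{[(4E)-5-phenylpent-4-en-1-yl]sulfanyl}-1H-tetrazole | C(CC/C=C/c1ccccc1)Sc1nnnn1-c1ccccc1 | intermediate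
7 | 1-phenyl-5-{[(4E)-5-phenylpent-4-en-1-yl]sulfonyl}-1H-tetrazole | O=S(=O)(CCC/C=C/c1ccccc1)c1nnnn1-c1ccccc1 | intermediate
8 | potassium α-sulfonyl carbanion of 7 (not isolated) | [K+].[CH-](CC/C=C/c1ccccc1)S(=O)(=O)c1nnnn1-c1ccccc1 | intermediate
9 | [(1E,5E,9R)-9-methyldodeca-1,5-dien-11-yn-1-yl]benzene | C[C@H](CC/C=C/CC/C=C/c1ccccc1)CC#C | intermediate
10 | dimethyl[(1E,4R,7E,11E)-2,4-dimethyl-12-phenyldodeca-1,7,11-trien-1-yl]alumane (not isolated) | C[C@H](CC/C=C/CC/C=C/c1ccccc1)C/C(C)=C/[Al](C)C | intermediate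
11 | [(1E,5E,9R,11E)-12-iodo-9,11-dimethyldodeca-1,5,11-trien-1-yl]benzene | C[C@H](CC/C=C/CC/C=C/c1ccccc1)C/C(C)=C/I | intermediate
12 | pent-3-yn-1-ol | CC#CCCO | starting material
13 | tert-butyldimethyl(pent-3-yn-1-yloxy)silane | CC#CCCO[Si](C)(C)C(C)(C)C | intermediate
14 | chloridobis(cyclopentadienyl)[(2E)-5-{[tert-butyl(dimethyl)silyl]oxy}pent-2-en-2-yl]zirconium (not isolated) | Cl[Zr](C1C=CC=C1)(C1C=CC=C1)/C(C)=C/CCO[Si](C)(C)C(C)(C)C | intermediate
15 | chlorido[(2E)-5-{[tert-butyl(dimethyl)silyl]oxy}pent-2-en-2-yl]zinc (not isolated) | Cl[Zn]/C(C)=C/CCO[Si](C)(C)C(C)(C)C | intermediate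
16 | tert-butyldimethyl{[(3E,5E,8R,11E,15E)-4,6,8-trimethyl-16-phenylhexadeca-3,5,11,15-tetraen-1-yl]oxy}silane | C[C@H](CC/C=C/CC/C=C/c1ccccc1)C/C(C)=C/C(C)=C/CCO[Si](C)(C)C(C)(C)C | intermediate
17 | (3E,5E,8R,11E,15E)-4,6,8-trimethyl-16-phenylhexadeca-3,5,11,15-tetraen-1-ol | C[C@H](CC/C=C/CC/C=C/c1ccccc1)C/C(C)=C/C(C)=C/CCO | intermediate
18 | (3E,5E,8R,11E,15E)-4,6,8-trimethyl-16-phenylhexadeca-3,5,11,15-tetraenal | C[C@H](CC/C=C/CC/C=C/c1ccccc1)C/C(C)=C/C(C)=C/CC=O | intermediate
19 | (3E,5E,8R,11E,15E)-4,6,8-trimethyl-16-phenylhexadeca-3,5,11,15-tetraenoic acid | C[C@H](CC/C=C/CC/C=C/c1ccccc1)C/C(C)=C/C(C)=C/CC(=O)O | intermediate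
20 | 2-{(3S,6R)-4,6-dimethyl-6-[(2R,5E,9E)-2-methyl-10-phenyldeca-5,9-dien-1-yl]-3,6-dihydro-1,2-dioxin-3-yl}acetic acid | C[C@H](CC/C=C/CC/C=C/c1ccccc1)C[C@]1(C)C=C(C)[C@H](CC(=O)O)OO1 | intermediate
21 | (3R,4S,4aR,7aS)-4-iodo-3,4a-dimethyl-3-[(2R,5E,9E)-2-methyl-10-phenyldeca-5,9-dien-1-yl]-3,4,4a,7a-tetrahydrofuro[3,2-c][1,2]dioxin-6(7H)-one | C[C@H](CC/C=C/CC/C=C/c1ccccc1)C[C@]1(C)[C@@H](I)[C@]2(C)OC(=O)C[C@@H]2OO1 | intermediate
22 | (3R,4aS,7aS)-3,4a-dimethyl-3-[(2R,5E,9E)-2-methyl-10-phenyldeca-5,9-dien-1-yl]-3,4,4a,7a-tetrahydrofuro[3,2-c][1,2]dioxin-6(7H)-one, CNP0365311.2 | C[C@H](CC/C=C/CC/C=C/c1ccccc1)C[C@]1(C)C[C@]2(C)OC(=O)C[C@@H]2OO1 | target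

**Step count and risks**
Total step count: 14. Longest linear sequence: 11 steps (1, 2, 5, 6, 8, 9, 10, 11, 12, 13, 14).

Step 12. What may go wrong: hydrogen abstraction by singlet oxygen (Schenck ene reaction, notably at the C2 hydrogens, which leads to a conjugated hydroperoxy acid) may overtake the (4+2) mode. The ene/(4+2) partition is a property of the diene and can only be mitigated, and the two facial diastereomers, being free acids, may resist separation. Fallback: the cycloaddition is moved ahead of the oxidation of C1. Setting out from dienol 17, the same sensitised photooxygenation (O2, tetraphenylporphyrin, light, CH2Cl2) should give 2-{(3S,6R)-4,6-dimethyl-6-[(2R,5E,9E)-2-methyl-10-phenyldeca-5,9-dien-1-yl]-3,6-dihydro-1,2-dioxin-3-yl}ethan-1-ol F1, a neutral compound from which the (3R,6S) diastereomer is removed on silica. Buffered Dess–Martin oxidation then gives the dioxinylacetaldehyde F2, which no longer contains a skipped diene, and Pinnick oxidation brings the route back at 20. Compounds 18 and 19 are bypassed.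

Step 8. What may go wrong: incomplete regiocontrol in the hydrozirconation (zirconium partly on C3) would carry a constitutional isomer into the diene, and residual Zr–H may reduce the vinyl iodide. Fallback: C1–C4 is built on the iodide by two regio-defined Negishi operations. From 11, Pd(PPh3)4-catalysed coupling with ethynylzinc bromide (from HC≡CMgBr and ZnBr2) should give the enyne [(1E,5E,9R,11E)-9,11-dimethyltetradeca-1,5,11-trien-13-yn-1-yl]benzene F3. Zr-catalysed methylalumination (AlMe3, Cp2ZrCl2 cat.) gives dimethyl[(1E,3E,6R,9E,13E)-2,4,6-trimethyl-14-phenyltetradeca-1,3,9,13-tetraen-1-yl]alumane F4, which after addition of n-BuLi is alkylated with oxirane to return at dienol 17. No silyl protection is needed.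

Step 14. What may go wrong: stannyl radicals may cleave the O–O bond, the C5 radical may fragment toward the peroxide instead of accepting hydrogen, and reversible stannyl addition may erode the styrene geometry. Fallback: the halogen and the radical step are avoided altogether. From 20, Brønsted-acid-catalysed Markovnikov hydro-lactonisation (catalytic CF3SO3H, CH2Cl2, −20 °C; protonation at C5, capture of the C4 cation by the tethered carboxyl) should lead directly to 22. The cost is possible ionisation of the allylic tertiary C6–O bond and loss of the C6 configuration, which is why this path is held in reserve.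

**Further compounds**
F1 | step 12 | 2-{(3S,6R)-4,6-dimethyl-6-[(2R,5E,9E)-2-methyl-10-phenyldeca-5,9-dien-1-yl]-3,6-dihydro-1,2-dioxin-3-yl}ethan-1-ol | C[C@H](CC/C=C/CC/C=C/c1ccccc1)C[C@]1(C)C=C(C)[C@H](CCO)OO1
F2 | step 12 | 2-{(3S,6R)-4,6-dimethyl-6-[(2R,5E,9E)-2-methyl-10-phenyldeca-5,9-dien-1-yl]-3,6-dihydro-1,2-dioxin-3-yl}acetaldehyde | C[C@H](CC/C=C/CC/C=C/c1ccccc1)C[C@]1(C)C=C(C)[C@H](CC=O)OO1
F3 | step 8 | [(1E,5E,9R,11E)-9,11-dimethyltetradeca-1,5,11-trien-13-yn-1-yl]benzene | C[C@H](CC/C=C/CC/C=C/c1ccccc1)C/C(C)=C/C#C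
F4 | step 8 | dimethyl[(1E,3E,6R,9E,13E)-2,4,6-trimethyl-14-phenyltetradeca-1,3,9,13-tetraen-1-yl]alumane | C[C@H](CC/C=C/CC/C=C/c1ccccc1)C/C(C)=C/C(C)=C/[Al](C)C
F0 | step 14 | none | none
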